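The target is what is asked of these flasks, and I follow it with one ratio: the rate of making target divided by the rate of consuming starting material, a division in which time drops out.

| flask | starting material | protic impurity | temperature | remark | time |
|---|---|---|---|---|---|
| west | 0.025 M (fed, over 20 min) | 0.025 M | 15 °C | run made earlier; the fed solution adds 0.50 times the starting volume |  |
| north | 0.038 M (fed, over 20 min) | 0.025 M | 37 °C | run made earlier; the fed solution adds 0.50 times the starting volume |  |
| Friday's | 0.050 M (fed, over 20 min) | 0.0250 M |  | at 5 °C throughout; the fed solution adds 0.50 times the starting volume | 1.5 h |
| Thursday's | 0.050 M (fed, over 20 min) | 0.0250 M |  | at 5 °C until 20 min, from then on at 45 °C; the fed solution adds 0.50 times the starting volume | 1.5 h |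

- west (time / min: target / %, starting material / %): 4.00: 0, 16; 6.00: 3, 24; 12.0: 5, 41; 25.0: 19, 38; 50.0: 26, 7
- north (time / min: target / %, starting material / %): 3.00: 3, 6; 6.00: 9, 5; 8.00: 13, 5; 12.0: 18, 7; 15.0: 22, 5

(standard deviation of a reading: 1.5 percentage points)

* which of the two ends with the higher amount of target, in percent of the starting material charged ("neither" if they lie within 2 percentage points) (Friday's / Thursday's / neither)
* target at the end, in percent of the starting material charged, Friday's
* target at the end, in percent of the starting material charged, Thursday's

- charges are per starting volume, the dose included; the dosed solution carries all of it
- percentages count the whole charge, also what has not yet gone in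
- a reading or a percentage of target counts all its forms, free or not

1. Fastest rung: in north the starting material stays level during the dose, so consumption matches inflow, and that mean level against the dosing rate gives a life of 1.12 min.

2. In west, the fall after the dose gives 14.8 min, which is longer than north's.

3. Carrying that ratio of lives on down to 5 °C, I reckon 47.7 min for Friday's, longer than the dose, so Friday's fills with starting material and, counted from mid-dose, has consumed a fraction 0.813 of its charge at the end.

4. Thursday's warm stage, at 45 °C, is hotter than north and lasts 62.5 of north's lives, so I count its charge as consumed in full.

5. West holds 0.280 of its consumed starting material as target and north 0.314, and their mean, 0.297, is my selectivity, the fraction of consumed starting material found as target.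

So I reckon 0.297 of the charge for Thursday's and 0.241 for Friday's, which puts Thursday's ahead.

The forecast, which differs from mine on both figures, gives Thursday's, with 21% for Friday's and 42% for Thursday's, noting that the “loss showed no slowing with impurity use”.

The flask gives Thursday's, with 10.7% for Friday's and 29.3% for Thursday's.

    starting material → side product A (k = 0.511 /h, Ea = 86.0 kJ/mol)
    crystals ⇌ target, rate k2*(cs2 - [target]) while solid is left; crystals form when [target] > cs2 (solubility = 19.0 mM, k = 19.2 /h)
    starting material → target (k = 0.387 /h, Ea = 91.0 kJ/mol)
    starting material + target → side product B (k = 94.6 /M/h, Ea = 61.0 kJ/mol)
    starting material + protic impurity → quenched substrate (k = 10.1 /M/h, Ea = 63.0 kJ/mol)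
    (constants at 5 °C)

Friday's consumes 82.4% of its charge but holds 0.129 of that as target, against my 0.297, and the main reason it ends below Thursday's is the difference in temperature programme: Friday's on Thursday's programme ends at 29.3% rather than 10.7%. The step in which starting material and target go to side product B is a part of the story, not the whole: Friday's without that step ends at 27.6% rather than 10.7%. A neighbour of Thursday's, the same flask with 0.13 M of starting material, has 0% of it left at the end, so my selectivity gives 0.297; that neighbour gives 18.4%, with side product B at 37.4% against Thursday's 22.4%.

The data stem from a simulated flask for substances that don't exist.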